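(The data are calculated from invented constants; scatter was added.)

One percent of the substrate charge is my unit of account. Substrate is the limiting reagent, because the flask's partner charge stands at 1.20 of it. Each unit turned into product takes one unit of partner and frees one of released group, so at the 5.0% mark the flask's partner has paid about 4.17% of its own charge, and at full conversion 16.7% of it stays over. The catalyst can hold at most 0.197% of the substrate, or 1.13% at 0.80 mM, less than the mark, so the books close on product plus that holding.

common to all: substrate 0.071 M; free catalyst 0.14 mM
- larch: partner 0.12 M; run made earlier
- elm: partner 0.19 M; run made earlier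
- flask: partner 0.0852 M

| run | time / min | product / % |
|---|---|---|
| larch | 2.50 | 0 |
| larch | 5.00 | 5 |
| larch | 8.00 | 7 |
| larch | 15.0 | 10 |
| larch | 30.0 | 21 |
| elm | 6.00 | 5 |
| elm | 12.0 | 10 |
| elm | 20.0 | 15 |
| elm | 25.0 | 17 |
| elm | 30.0 | 18 |

(standard deviation of a reading: 1.5 percentage points)

- what was read earlier has a scatter of 1.5 percentage points, one standard deviation
- steps that have been proposed: substrate + free catalyst -> catalyst intermediate A; catalyst intermediate A -> catalyst intermediate B; partner + catalyst intermediate B <-> catalyst intermediate C; catalyst intermediate C <-> released group + catalyst intermediate D; catalyst intermediate D -> free catalyst + product; free catalyst <-> dormant form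
- no earlier run changes the charge of free catalyst; that part of a forecast is a guess

1. factor on the rate of making product when 5.0% of the substrate are converted if partner is charged twice over
2. factor on the rate when 5.0% of the substrate are converted if free catalyst is charged at 0.80 mM instead

The ledger has no clock, so I read one from larch, which makes 7% in 8.00 min and 14 percentage points in the next 22.0 min. That reads 1.38, loosely given the scatter: the early premium, the rate before a break over the rate after it. Larch's average rate puts larch's own mark near 7.14 min, about at the break; I assume the flask's mark lies there too, at the later rate. At 0.80 mM the catalyst is 5.71 times larger and the mark comes near 1.25 min, inside the early stretch. The proposed step into the dormant form takes no second reagent, so I suppose the premium runs on the clock and reckon the factor for 0.80 mM at 7.86. Elm reaches 10% at 12.0 min and larch at 15.0 min; assuming that order holds at the flask's partner charge, the factor for doubled partner reads near 1.40.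

The forecast gives 1.35 for doubled partner and 5.5 for 0.80 mM, holding that “rate should scale with charge”, so on the second it stands lower than mine.

    substrate + free catalyst → catalyst intermediate A (k = 5.67 L mol⁻¹ s⁻¹)
    catalyst intermediate A → catalyst intermediate B (k = 12.7 s⁻¹)
    partner + catalyst intermediate B ⇌ catalyst intermediate C (K = 11.6 L mol⁻¹, k = 3.94 L mol⁻¹ s⁻¹)
    catalyst intermediate C ⇌ released group + catalyst intermediate D (K = 0.0378 M, k = 0.458 s⁻¹)
    catalyst intermediate D → free catalyst + product (k = 0.384 s⁻¹)
    free catalyst ⇌ dormant form (K = 2.80, k = 0.00885 s⁻¹)

The flask gives 1.21, below my reckoning, and 7.58, below my 7.86, which rested on the premium; per unit of catalyst charged, 7.58 leaves 1.33. Read with its break at 5.00 min, the flask's own premium is 1.36. While the flask's round turned, free catalyst went over into the dormant form, which holds 27.5% of the catalyst at 5.00 min. It then holds 34.9% at 25.0 min and still 34.6% at 50.0 min.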